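**Strategy.** Both 3-hydroxy-4,4,6,6-tetramethylcyclohex-2-ene-1,5-dione rings (C2 bears the bridging CH, C3 the enol OH) are disconnected at C1–C2 and C3–C4. This shows that C1(=O)–C6Me2–C5(=O)–C4Me2 of each ring is the intact carbon square of commercial 2,2,4,4-tetramethylcyclobutane-1,3-dione. C2, C3 and the bridging CH(i-Bu) belong to achiral dimethyl 3-isobutylglutarate. In one operation the bis-enolate of this diester adds to two cyclobutanediones; strain-driven retro-Claisen opening and Dieckmann reclosure insert each ester Cα–C(=O) pair into a four-membered ring. This double two-carbon ring expansion (4 → 6) should give the target directly.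

Key step: step 2

Remarks on the chemistry:
- The target is achiral (the bridging CH carries two identical rings) and each β-triketone is drawn as one of its degenerate enol tautomers, so no stereocentre has to be controlled.
- 3-Isobutylglutaric acid and 2,2,4,4-tetramethylcyclobutane-1,3-dione are taken as commercial.
- The route has only two steps, so two steps, not three, are ranked at the end.

**Compounds**
- 1: 3-isobutylglutaric acid, i.e. 3-(2-methylpropyl)pentanedioic acid (achiral).
- 2: dimethyl 3-isobutylglutarate (achiral).
- 3: 2,2,4,4-tetramethylcyclobutane-1,3-dione (dimethylketene dimer).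
- 4: dilithium bis-enolate of 2 (both ester α-carbons deprotonated; enolate geometry not defined).
- 5: dilithium bis-aldolate, dimethyl 3-isobutyl-2,4-bis(1-oxido-2,2,4,4-tetramethyl-3-oxocyclobutyl)pentanedioate (mixture of diastereomers).
- 6: ring-opened dienolate, the dilithium bis(β-keto ester enolate) of dimethyl 3-isobutyl-2,4-bis(2,2,4-trimethyl-3-oxopentanoyl)pentanedioate.
- 7: Watsonianone A, 2,2'-(3-methylbutane-1,1-diyl)bis(3-hydroxy-4,4,6,6-tetramethylcyclohex-2-ene-1,5-dione) (achiral).

**Route**

Step 1
Reactants: 1 3-isobutylglutaric acid
Product: 2 dimethyl 3-isobutylglutarate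
Conditions: MeOH (solvent), cat. H2SO4, reflux
Reagents that add atoms: methanol, CO
Why: Fischer esterification, driven to the diester by the large excess of methanol; no stereocentre is involved because C3 carries two identical arms.

Step 2
Reactants: 2 dimethyl 3-isobutylglutarate; 3 2,2,4,4-tetramethylcyclobutane-1,3-dione (2.2 equiv)
Product: 7 Watsonianone A, via dilithium bis-enolate 4 (not isolated), via dilithium bis-aldolate 5 (not isolated), via ring-opened dienolate 6 (not isolated)
Conditions: LDA (2.1 equiv), THF, −78 °C; cannulate into 3 (2.2 equiv), THF, −78 → 0 °C; then KOt-Bu (3 equiv), 0 → 60 °C; then 1 M HCl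
Reagents that add atoms: none
Why: Proposed new method: each ester enolate carbon of 4 adds to a strained, non-enolisable C=O of 3 (aldol, 5), the tertiary cyclobutoxide then cleaves the adjacent C(O)–CMe2 ring bond in a strain-driven retro-Claisen step to an isopropyl-ketone enolate that is quenched internally by the new, more acidic β-keto ester C–H (6), and KOt-Bu regenerates the Me2C enolate, which closes onto the methyl ester with loss of methoxide (Dieckmann), so that the four carbons of each cyclobutanedione plus one ester Cα–C=O pair become one six-membered β-triketone, a two-carbon ring expansion carried out on both arms. The closest known reaction types are the nucleophilic ring-opening of 3 by alkoxides or amines to 2,2,4-trimethyl-3-oxopentanoyl derivatives, the base-induced cleavage of 3-hydroxycyclobutanones, the Dieckmann closure of 2,2,4,4-tetramethyl-3,5-dioxo esters to syncarpic acid, and two-carbon insertions of arynes into the C–C bond of β-dicarbonyl compounds. Each ring closes in a 6-(enolendo)-exo-trig Claisen attack of the Me2C enolate carbon on the ester carbonyl of its own arm; closure onto the ester of the other arm would need an eight-membered ring and is not expected. No stereocentre survives, since the Cα centres of 5 become enol carbons and the bridging CH carries two identical rings, so the diastereomer mixture at the stage of 5 is without consequence. The step needs both aldol additions to be complete before any fragmentation (an early-formed acidic β-keto ester C–H would quench the second ester enolate), which the inverse addition into excess 3 at −78 °C is meant to secure, and it needs C- rather than O-acylation in the closure, which is expected on thermodynamic grounds because enol-lactone and open-chain isomers can revert under KOt-Bu while the β-triketone enolate is the sink. Relief of cyclobutane strain and formation of two strongly stabilised β-triketone enolates should drive the cascade, and the acidic product should be separable from neutral by-products by base extraction.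

**Compound list**

1 | 3-isobutylglutaric acid [3-(2-methylpropyl)pentanedioic acid] | CC(C)CC(CC(=O)O)CC(=O)O | starting material
2 | dimethyl 3-isobutylglutarate | COC(=O)CC(CC(C)C)CC(=O)OC | intermediate
3 | 2,2,4,4-tetramethylcyclobutane-1,3-dione | CC1(C)C(=O)C(C)(C)C1=O | starting material
4 | dilithium bis-enolate of 2 (enolate geometry not defined) | [Li+].[Li+].COC([O-])=CC(CC(C)C)C=C([O-])OC | intermediate
5 | dilithium bis-aldolate, dimethyl 3-isobutyl-2,4-bis(1-oxido-2,2,4,4-tetramethyl-3-oxocyclobutyl)pentanedioate (mixture of diastereomers) | [Li+].[Li+].COC(=O)C(C(CC(C)C)C(C(=O)OC)C1([O-])C(C)(C)C(=O)C1(C)C)C1([O-])C(C)(C)C(=O)C1(C)C | intermediate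
6 | ring-opened dienolate, dilithium bis-enolate of dimethyl 3-isobutyl-2,4-bis(2,2,4-trimethyl-3-oxopentanoyl)pentanedioate | [Li+].[Li+].COC(=O)C(=C([O-])C(C)(C)C(=O)C(C)C)C(CC(C)C)C(C(=O)OC)=C([O-])C(C)(C)C(=O)C(C)C | intermediate
7 | Watsonianone A, 2,2'-(3-methylbutane-1,1-diyl)bis(3-hydroxy-4,4,6,6-tetramethylcyclohex-2-ene-1,5-dione) (achiral) | CC(C)CC(C1=C(O)C(C)(C)C(=O)C(C)(C)C1=O)C1=C(O)C(C)(C)C(=O)C(C)(C)C1=O | target

**Totals.** Total step count: 2. Longest linear sequence: 2 steps (1 → 2 → 7; compound 3 enters as a commercial reactant in step 2).

**Steps most likely to fail** (both steps of the route, the riskier first)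

1. Step 2 (Proposed new method). Three processes may go wrong. The aldol addition of the β-branched bis-enolate to the hindered cyclobutanone carbonyls may be sluggish or reversible. If one arm fragments before the other has added, its acidic β-keto ester C–H would quench the remaining ester enolate. The closure may stall at the bis(β-keto ester) enolate or proceed by O-acylation. The fallback uses known chemistry, sets out from 3 and comes back to the route at 7. Methanolysis of 3 (NaOMe, MeOH) should open the four-membered ring to methyl 2,2,4-trimethyl-3-oxopentanoate F1. Its lithium enolate (LDA, THF, −78 °C) would be C-acetylated with acetyl chloride to methyl 2,2,4,4-tetramethyl-3,5-dioxohexanoate F2. Dieckmann closure (NaOMe, MeOH, reflux) should then give syncarpic acid F3. Two equivalents of F3 and 3-methylbutanal (isovaleraldehyde, CC(C)CC=O) under amine catalysis (piperidine or L-proline, CH2Cl2, rt) should form the Knoevenagel alkylidene 2-(3-methylbutylidene)-4,4,6,6-tetramethylcyclohexane-1,3,5-trione F4 in the flask. The second equivalent of F3 adds to it in a Michael reaction to give 7.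

2. Step 1. Esterification may remain incomplete because of the water equilibrium, leaving half-ester or cyclic anhydride. The fallback sets out from 1 and comes back at 2. It forms the O–CH3 bonds by irreversible SN2 alkylation of the dicarboxylate (K2CO3, MeI, DMF, rt) instead of the acyl C–O bonds by addition–elimination. It makes no new compound (F0).

**Further compounds**

F1 | step 2 | methyl 2,2,4-trimethyl-3-oxopentanoate | COC(=O)C(C)(C)C(=O)C(C)C
F2 | step 2 | methyl 2,2,4,4-tetramethyl-3,5-dioxohexanoate | COC(=O)C(C)(C)C(=O)C(C)(C)C(C)=O
F3 | step 2 | syncarpic acid (5-hydroxy-2,2,6,6-tetramethylcyclohex-4-ene-1,3-dione) | CC1(C)C(O)=CC(=O)C(C)(C)C1=O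
F4 | step 2 | 2-(3-methylbutylidene)-4,4,6,6-tetramethylcyclohexane-1,3,5-trione | CC(C)CC=C1C(=O)C(C)(C)C(=O)C(C)(C)C1=O
F0 | step 1 | none | none
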